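**Plan**

- Numbering of the target as 4,6-dioxatricyclo[5.4.0.0^{1,5}]undec-9-ene: C1 quaternary, C3 carries the isopropenyl group, O4, C5 acetal, O6, C7 (Me), C8 (Br), C9=C10 (Br), C11 (Me2). Ring A is the carbocycle; the oxolane (C1–C2–C3–O4–C5) and the oxetane (C1–C5–O6–C7) share the C1–C5 bond.
- Enabling feature: the acetal carbon C5 lies between O4, which is bound to an allylic carbon (C3, next to the isopropenyl group), and O6, which is bound to C7 with the C8 bromine anti to it. This is an aldehyde caught between an allyl cation five atoms away and a trans-bromohydrin alkoxide (a cis-epoxide plus bromide), much as in the presumed biogenesis from a seco-chamigrene aldehyde.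
- Retrosynthesis: O4–C3, O6–C5 and C8–Br are cut in one operation, leading back to a constitutional isomer of the target, an epoxy aldehyde with a primary allylic bromide. Then the epoxide oxygen, the C1–C2 bond (enolate alkylation) and C10–Br (allylic bromination of safranal) are removed.
- Forward: ring A and C5 come intact from safranal. Bromination, α-alkylation (all 15 carbons, quaternary C1), reduction, directed epoxidation and oxidation give the precursor; the last step closes the oxolane first and then the oxetane.
- Stereochemistry: the absolute configuration comes from a kinetic resolution in the hydroxyl-directed vanadium epoxidation (epoxide syn to CH2OH sets C7 against C1). C8 follows from anti epoxide opening, C5 from the cis ring fusion, C3 from convex-face closure of the bicyclic acetal.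

Key step: step 6

Remark: the sense of enantiomer discrimination of the chiral vanadium catalyst at a quaternary homoallylic centre cannot be assigned by analogy, so the ligand antipode would be fixed by one test run on the racemate; the (R)-alcohol is written as the matched enantiomer.

**Step 1**
Reactants: 1 safranal (2,6,6-trimethylcyclohexa-1,3-diene-1-carbaldehyde)
Product: 2 (±)-5-bromo-2,6,6-trimethylcyclohexa-1,3-diene-1-carbaldehyde
Conditions: NBS (1.05 equiv), AIBN (5 mol %), PhCF3, 80 °C
Reagents that add atoms: N-bromosuccinimide, O=C1CCC(=O)N1Br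
Why: Wohl–Ziegler allylic bromination: hydrogen abstraction from C5–H2, the only ring methylene, gives a pentadienyl radical conjugated with the formyl group, and bromine transfer at the terminus next to the gem-dimethyl carbon keeps the dienal conjugated (allylic isomers should equilibrate to this one), the new stereocentre being racemic and erased in step 2.

**Step 2**
Reactants: 2 (±)-5-bromo-2,6,6-trimethylcyclohexa-1,3-diene-1-carbaldehyde; 3 (2E)-1,4-dibromo-2-methylbut-2-ene
Product: 5 (±)-5-bromo-1-[(2E)-4-bromo-3-methylbut-2-en-1-yl]-2,6,6-trimethylcyclohexa-2,4-diene-1-carbaldehyde, via potassium trienolate 4 (not isolated)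
Conditions: KN(SiMe3)2 (1.05 equiv), THF, −78 °C; then added to 3 (3 equiv), THF, −78 → −20 °C
Reagents that add atoms: none
Why: Deconjugative α-alkylation of an extended enolate, as known for cyclocitral, safranal and cyclogeranate esters: trienolate 4 should react at its α-carbon by SN2 at the CH2Br group of 3 that is remote from the methyl-bearing alkene carbon (3 in excess against double alkylation), which builds the quaternary centre as a racemate, moves the diene into the 2,4-position with bromine on C5 and joins all fifteen carbons.

**Step 3**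
Reactants: 5 (±)-5-bromo-1-[(2E)-4-bromo-3-methylbut-2-en-1-yl]-2,6,6-trimethylcyclohexa-2,4-diene-1-carbaldehyde
Product: 6 (±)-[5-bromo-1-[(2E)-4-bromo-3-methylbut-2-en-1-yl]-2,6,6-trimethylcyclohexa-2,4-dien-1-yl]methanol
Conditions: i-Bu2AlH (1.2 equiv), CH2Cl2, −78 °C; aq. potassium sodium tartrate (KNaC4H4O6)
Reagents that add atoms: none
Why: 1,2-Reduction of the neopentyl aldehyde by i-Bu2AlH at low temperature, where the allylic and alkenyl bromides are inert and the aluminium alkoxide should not cyclise onto the allyl bromide, supplies the hydroxyl group that directs step 4.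

**Step 4**
Reactants: 6 (±)-[5-bromo-1-[(2E)-4-bromo-3-methylbut-2-en-1-yl]-2,6,6-trimethylcyclohexa-2,4-dien-1-yl]methanol
Product: 7 [(1R,5R,6S)-3-bromo-5-[(2E)-4-bromo-3-methylbut-2-en-1-yl]-4,4,6-trimethyl-7-oxabicyclo[4.1.0]hept-2-en-5-yl]methanol
Conditions: VO(O-i-Pr)3 (2 mol %), chiral bishydroxamic acid ligand from trans-cyclohexane-1,2-diamine (4 mol %), cumene hydroperoxide (0.55 equiv), toluene, 0 °C → rt, stopped near half conversion
Reagents that add atoms: cumene hydroperoxide, CC(C)(OO)c1ccccc1
Why: Hydroxyl-directed vanadium-catalysed epoxidation of a homoallylic alcohol run as a kinetic resolution: the CH2OH group can deliver oxygen only to the face of the ring C2=C3 bond syn to itself (the bromo-alkene and the side-chain alkene being too electron-poor or too remote), so each enantiomer offers the chiral catalyst the opposite enantioface and the matched (R)-6 should be epoxidised first, which fixes the absolute configuration and places the epoxide cis to the future acetal carbon, unreacted (S)-6 being removed by chromatography.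

**Step 5**
Reactants: 7 [(1R,5R,6S)-3-bromo-5-[(2E)-4-bromo-3-methylbut-2-en-1-yl]-4,4,6-trimethyl-7-oxabicyclo[4.1.0]hept-2-en-5-yl]methanol
Product: 8 (1R,5S,6S)-3-bromo-5-[(2E)-4-bromo-3-methylbut-2-en-1-yl]-4,4,6-trimethyl-7-oxabicyclo[4.1.0]hept-2-ene-5-carbaldehyde
Conditions: Dess–Martin periodinane (1.3 equiv), pyridine (3 equiv), CH2Cl2, 0 °C → rt
Reagents that add atoms: none
Why: Dess–Martin oxidation of the neopentyl primary alcohol under pyridine buffer, mild enough for the allylic epoxide and the allylic bromide, should give an aldehyde that cannot enolise because its α-carbon is quaternary.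

**Step 6**
Reactants: 8 (1R,5S,6S)-3-bromo-5-[(2E)-4-bromo-3-methylbut-2-en-1-yl]-4,4,6-trimethyl-7-oxabicyclo[4.1.0]hept-2-ene-5-carbaldehyde
Product: 10 (1S,3R,5S,7S,8S)-8,10-dibromo-7,11,11-trimethyl-3-(prop-1-en-2-yl)-4,6-dioxatricyclo[5.4.0.0^{1,5}]undec-9-ene (CNP0141320.1), via 2-bromooxolane 9 (not isolated)
Conditions: ZnBr2 (20 mol %), 2,6-di-tert-butyl-4-methylpyridine (20 mol %), 4 Å MS, CH2Cl2, −20 °C → rt; Et3N quench
Reagents that add atoms: none
Why: Proposed new method: ZnBr2 should ionise the primary allylic C–Br bond with participation of the aldehyde oxygen, which attacks the internal allyl terminus (5-exo-trig, SN2′; the 7-endo mode would put an E-alkene into a seven-membered ring) and closes the oxolane as the 2-bromooxolane/oxocarbenium bromozincate 9, after which the bromide set free opens the cis-epoxide at its allylic carbon with inversion while the released tertiary oxygen collapses onto the anomeric carbon (4-exo-trig on the oxocarbenium), so that 8 isomerises to 10 with one bromide serving as leaving group and as nucleophile. The closest known reaction types are the halide-relay coupling of epoxides with carbonyl groups (Lewis acid/halide-catalysed formation of 1,3-dioxolanes and cyclic carbonates), the Lewis-acid-catalysed insertion of epoxides into α-halo ethers to give 2-haloalkyl acetals, and carbonyl-oxygen participation in the ionisation of γ-halo and γ,δ-unsaturated carbonyl compounds; their union in one molecule, the allylic trigger and the closure of a four-membered acetal are not known. C8 is set by backside attack of bromide on the epoxide (Br anti to O6), C5 by the fact that only a cis-fused 2,7-dioxabicyclo[3.2.0]heptane can form on the face that the epoxide oxygen occupies, and C3 by closure of that bicycle: O-allylation is expected to be reversible through 9 (α-bromo ethers dealkylate), and the epimer with the isopropenyl group on the convex face, away from the oxetane, should be captured preferentially. The step needs the tertiary oxygen not to alkylate the allyl unit and the epoxide to open at C8 and not at C7: the first is secured because that oxygen stays masked as the epoxide until the allyl bromide has been consumed, the second because C8 is allylic and open to backside attack whereas C7 is tertiary and flanked by the quaternary C1. The isomerisation is estimated to be mildly exergonic, the strain of the new oxetane being paid for by loss of the oxirane and of the C=O π bond, and it forms no stoichiometric by-product.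

**Compound list**

1 | safranal (2,6,6-trimethylcyclohexa-1,3-diene-1-carbaldehyde) | O=CC1=C(C)C=CCC1(C)C | starting material
2 | (±)-5-bromo-2,6,6-trimethylcyclohexa-1,3-diene-1-carbaldehyde | O=CC1=C(C)C=CC(Br)C1(C)C | intermediate
3 | (2E)-1,4-dibromo-2-methylbut-2-ene | BrC/C=C(C)/CBr | starting material
4 | potassium trienolate of 2 (potassium (3-bromo-2,2,6-trimethylcyclohexa-3,5-dien-1-ylidene)methanolate) | [K+].[O-]C=C1C(C)=CC=C(Br)C1(C)C | intermediate (not isolated)
5 | (±)-5-bromo-1-[(2E)-4-bromo-3-methylbut-2-en-1-yl]-2,6,6-trimethylcyclohexa-2,4-diene-1-carbaldehyde | O=CC1(C/C=C(C)/CBr)C(C)=CC=C(Br)C1(C)C | intermediate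
6 | (±)-[5-bromo-1-[(2E)-4-bromo-3-methylbut-2-en-1-yl]-2,6,6-trimethylcyclohexa-2,4-dien-1-yl]methanol | OCC1(C/C=C(C)/CBr)C(C)=CC=C(Br)C1(C)C | intermediate
7 | [(1R,5R,6S)-3-bromo-5-[(2E)-4-bromo-3-methylbut-2-en-1-yl]-4,4,6-trimethyl-7-oxabicyclo[4.1.0]hept-2-en-5-yl]methanol (epoxide cis to CH2OH) | OC[C@]1(C/C=C(C)/CBr)[C@]2(C)O[C@@H]2C=C(Br)C1(C)C | intermediate
8 | (1R,5S,6S)-3-bromo-5-[(2E)-4-bromo-3-methylbut-2-en-1-yl]-4,4,6-trimethyl-7-oxabicyclo[4.1.0]hept-2-ene-5-carbaldehyde | O=C[C@]1(C/C=C(C)/CBr)[C@]2(C)O[C@@H]2C=C(Br)C1(C)C | intermediate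
9 | (1R,5S,6S,5′R)-2′,3-dibromo-4,4,6-trimethyl-5′-(prop-1-en-2-yl)spiro[7-oxabicyclo[4.1.0]hept-2-ene-5,3′-oxolane], both C2′ anomers, in equilibrium with its oxocarbenium bromozincate | C=C(C)[C@H]1C[C@@]2(C(Br)O1)[C@]3(C)O[C@@H]3C=C(Br)C2(C)C | intermediate (not isolated)
10 | (1S,3R,5S,7S,8S)-8,10-dibromo-7,11,11-trimethyl-3-(prop-1-en-2-yl)-4,6-dioxatricyclo[5.4.0.0^{1,5}]undec-9-ene (CNP0141320.1) | C=C(C)[C@H]1C[C@@]23[C@@H](O1)O[C@]2(C)[C@@H](Br)C=C(Br)C3(C)C | target

**Count and risks**

Total steps: 6. Longest linear sequence: 6 (1 → 10; 3 is purchased).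

1. Step 6 (the proposed new method). What may go wrong: Lewis-acid rearrangement of the allylic epoxide before it is captured, opening of the epoxide at the tertiary carbon, direct allylation of the tertiary oxygen once it is set free, or poor facial control at C3 during oxolane closure. Fallback with known reactions, from 8 to 10: Pinnick oxidation (NaClO2, NaH2PO4, 2-methylbut-2-ene, t-BuOH/H2O) would give epoxy acid F1. KHCO3 in DMF would close the γ-lactone by intramolecular SN2′ alkylation of the carboxylate (5-exo) to epoxy lactone F2, where C3 epimers, if formed, are separated. Li2NiBr4 in THF would open the allylic epoxide anti to give bromohydrin lactone F3. i-Bu2AlH at −78 °C would reduce it to lactol F4. A Mitsunobu cyclodehydration (PPh3, diisopropyl azodicarboxylate, THF, 0 °C), the known way of closing a strained bicyclic oxetane acetal from a hemiacetal and a neighbouring hydroxyl group, would return to 10.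

2. Step 4. What may go wrong: insufficient rate difference between the two enantiomers at the chiral vanadium catalyst, or competing epoxidation of the side-chain alkene. Fallback, from 6 to 7: the enantiomers of 6 are separated by preparative chromatography on a chiral stationary phase to give (R)-alcohol F5, which is epoxidised with the achiral hydroxyl-directed system VO(acac)2/t-BuOOH in CH2Cl2 to return to 7.

3. Step 2. What may go wrong: SN2 at the other CH2Br terminus of 3, double alkylation of 3, or O-alkylation of the enolate. Fallback, from 2 to 6: enolate 4 is alkylated with ethyl (2E)-4-bromo-2-methylbut-2-enoate (one electrophilic carbon only) to give aldehyde ester F6. i-Bu2AlH reduces both carbonyl groups to diol F7. An Appel reaction (CBr4, PPh3, CH2Cl2, 0 °C) converts only the allylic hydroxyl group into the bromide, the neopentyl one being inert to SN2, and returns to 6.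

**Further compounds**

F1 | step 6 | (1R,5S,6S)-3-bromo-5-[(2E)-4-bromo-3-methylbut-2-en-1-yl]-4,4,6-trimethyl-7-oxabicyclo[4.1.0]hept-2-ene-5-carboxylic acid | OC(=O)[C@]1(C/C=C(C)/CBr)[C@]2(C)O[C@@H]2C=C(Br)C1(C)C
F2 | step 6 | (1R,5S,6S,5′R)-3-bromo-4,4,6-trimethyl-5′-(prop-1-en-2-yl)spiro[7-oxabicyclo[4.1.0]hept-2-ene-5,3′-oxolan]-2′-one | C=C(C)[C@H]1C[C@@]2(C(=O)O1)[C@]3(C)O[C@@H]3C=C(Br)C2(C)C
F3 | step 6 | (3R,5S,9S,10S)-7,9-dibromo-10-hydroxy-6,6,10-trimethyl-3-(prop-1-en-2-yl)-2-oxaspiro[4.5]dec-7-en-1-one | C=C(C)[C@H]1C[C@@]2(C(=O)O1)[C@](C)(O)[C@@H](Br)C=C(Br)C2(C)C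
F4 | step 6 | (3R,5S,9S,10S)-7,9-dibromo-6,6,10-trimethyl-3-(prop-1-en-2-yl)-2-oxaspiro[4.5]dec-7-ene-1,10-diol (both C1 anomers) | C=C(C)[C@H]1C[C@@]2(C(O)O1)[C@](C)(O)[C@@H](Br)C=C(Br)C2(C)C
F5 | step 4 | [(1R)-5-bromo-1-[(2E)-4-bromo-3-methylbut-2-en-1-yl]-2,6,6-trimethylcyclohexa-2,4-dien-1-yl]methanol | OC[C@]1(C/C=C(C)/CBr)C(C)=CC=C(Br)C1(C)C
F6 | step 2 | ethyl (2E)-4-[(±)-5-bromo-1-formyl-2,6,6-trimethylcyclohexa-2,4-dien-1-yl]-2-methylbut-2-enoate | CCOC(=O)/C(C)=C/CC1(C=O)C(C)=CC=C(Br)C1(C)C
F7 | step 2 | (2E)-4-[(±)-5-bromo-1-(hydroxymethyl)-2,6,6-trimethylcyclohexa-2,4-dien-1-yl]-2-methylbut-2-en-1-ol | OC/C(C)=C/CC1(CO)C(C)=CC=C(Br)C1(C)C
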